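**Retrosynthetic overview**
1. The ester C–O bond is made last (Steglich). The alkenyl unit is joined to cyclobutane C1 by a Ni-catalysed decarboxylative alkenylation of a cyclobutanecarboxylic acid, which should converge on the trans isomer under control of C2.
2. That acid comes from retro-Claisen opening of a 3-acetylbicyclo[3.2.0]heptan-2-one. The cyclopentanone is a temporary ring: its C3/C4 become the two CH2 groups of the 3-oxobutyl chain and its carbonyl carbon finally leaves as CO2.
3. The bicycle is made by one Cu(I)-catalysed intramolecular [2+2] photocycloaddition of (S)-7-methylocta-1,6-dien-3-ol. It forms both new cyclobutane bonds (C1–C2 and C3–C4, the latter at the quaternary carbon) and relays the carbinol configuration into the ring.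
4. Enabling feature: cyclobutane C1 and C2 are adjacent methines that each carry a chain. The C1–C4 edge (as a vinyl group) and the C2–C3 edge (as Me2C=CH) can therefore be tied by a three-atom tether (one sacrificial carbinol carbon on C1 plus the two chain CH2 on C2) into a 1,6-diene whose OH and two alkenes chelate Cu(I).
5. Ring order: the temporary cyclopentane and the cyclobutane close together in step 3, the four-membered ring being the last and only permanent ring; the five-membered ring is cut in step 6.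

Key step: step 3

Remark: cyclobutane locants follow the target (C1 = CH bearing the pentenyl unit, C2 = CH bearing the 3-oxobutyl chain, C3 = CMe2, C4 = CH2). Step 3 is assumed to be endo-selective, as is usual for free 1,6-dien-3-ols, and this fixes the (S)-dienol as the enantiomer to prepare.

**Route**

Step 1
Reactants: 1 5-bromo-2-methylpent-2-ene; 2 acrolein
Product: 4 rac-7-methylocta-1,6-dien-3-ol, via (4-methylpent-3-en-1-yl)magnesium bromide 3 (not isolated)
Conditions: Mg, THF, rt; then 2, −78 °C → 0 °C; aq. NH4Cl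
Reagents that add atoms: none
Why: Grignard 1,2-addition to the enal at low temperature should give the allylic alcohol; the new carbinol centre forms as a racemate and is resolved in step 2.

Step 2
Reactants: 4 rac-7-methylocta-1,6-dien-3-ol
Product: 5 (3S)-7-methylocta-1,6-dien-3-ol
Conditions: Ti(OiPr)4 (cat.), D-(−)-diisopropyl tartrate (cat.), t-BuOOH (0.6 equiv), 4 Å MS, CH2Cl2, −20 °C
Reagents that add atoms: none
Why: Sharpless kinetic resolution: with the D-(−)-tartrate catalyst the (R)-allylic alcohol should be epoxidised much faster, so the (S)-enantiomer is recovered, and the isolated trisubstituted alkene is not a substrate for the Ti–tartrate/t-BuOOH system.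

Step 3
Reactants: 5 (3S)-7-methylocta-1,6-dien-3-ol
Product: 6 (1R,2S,5R)-6,6-dimethylbicyclo[3.2.0]heptan-2-ol
Conditions: (CuOTf)2·C6H6 (5 mol%), Et2O, hν 254 nm (quartz), rt; exo epimer removed by chromatography
Reagents that add atoms: none
Why: Kochi–Salomon reaction: Cu(I) binds both C=C bonds of the 1,6-diene and the C3 hydroxyl, and excitation of this complex joins diene C2 to C6 and C1 to C7. The closest known reaction type is the CuOTf-catalysed photobicyclisation of 1,6-heptadien-3-ols to bicyclo[3.2.0]heptan-2-ols. The temporary cyclopentane closes in the 1,5 (5-exo) mode imposed by the three-atom tether, and the cyclobutane closes by the second bond (C1–C7, the CH2–CMe2 bond at the quaternary carbon), i.e. a straight and not a crossed [2+2]. The two bridgeheads are necessarily cis, and their absolute configuration should be relayed from the (S)-carbinol, which sits endo in the tridentate Cu chelate, so that C5 (the later cyclobutane C2) is set as R. The step needs straight over crossed addition, secured by the 1,6-spacing, and endo over exo facial selectivity, secured by hydroxyl coordination; the exo epimer would give the enantiomeric ketone in step 4 and is therefore separated here.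

Step 4
Reactants: 6 (1R,2S,5R)-6,6-dimethylbicyclo[3.2.0]heptan-2-ol
Product: 7 (1R,5R)-6,6-dimethylbicyclo[3.2.0]heptan-2-one
Conditions: TPAP (cat.), NMO, 4 Å MS, CH2Cl2, rt
Reagents that add atoms: none
Why: Ley–Griffith oxidation removes the relay carbinol centre under neutral conditions; the cis ring fusion is the stable one, so the bridgeheads should not epimerise.

Step 5
Reactants: 7 (1R,5R)-6,6-dimethylbicyclo[3.2.0]heptan-2-one
Product: 8 (1R,5R)-3-acetyl-6,6-dimethylbicyclo[3.2.0]heptan-2-one (C3 epimers/enol form)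
Conditions: MgBr2·OEt2, i-Pr2NEt, CH2Cl2, rt
Reagents that add atoms: 1-acetyl-1H-benzotriazole, CC(=O)n1nnc2ccccc12
Why: Soft-enolisation C-acylation (crossed Claisen type): the magnesium enolate should form at the C3 methylene, because enolisation toward bridgehead C1 would place a double bond at the ring fusion; the new C3 centre is of no consequence (enolised β-diketone, lost in step 6).

Step 6
Reactants: 8 (1R,5R)-3-acetyl-6,6-dimethylbicyclo[3.2.0]heptan-2-one
Product: 9 (1R,2R)-3,3-dimethyl-2-(3-oxobutyl)cyclobutane-1-carboxylic acid (cis)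
Conditions: 1 M aq. NaOH, 60 °C; then HCl to pH 2
Reagents that add atoms: sodium hydroxide, [Na+].[OH-]
Why: Retro-Claisen (acid cleavage of a 2-acylcycloalkanone): hydroxide should add to the strained ring carbonyl, the C2–C3 bond breaks to the methyl ketone enolate and carboxylate formation makes the opening irreversible; neither ring stereocentre is touched, so the cis acid results.

Step 7
Reactants: 10 pent-4-yn-1-ol
Product: 11 tert-butyl(pent-4-yn-1-yloxy)diphenylsilane
Conditions: imidazole, DMF, rt
Reagents that add atoms: tert-butyl(chloro)diphenylsilane, CC(C)(C)[Si](Cl)(c1ccccc1)c1ccccc1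
Why: Standard silylation of the primary alcohol; the TBDPS ether is chosen to survive the Lewis-acidic bromoborane of step 8 and the organometallics of step 9; no stereocentre.

Step 8
Reactants: 11 tert-butyl(pent-4-yn-1-yloxy)diphenylsilane
Product: 13 [(4-bromopent-4-en-1-yl)oxy](tert-butyl)diphenylsilane, via (Z)-2-bromoalkenyl-9-BBN adduct 12 (not isolated)
Conditions: CH2Cl2, 0 °C; then AcOH, rt
Reagents that add atoms: B-bromo-9-borabicyclo[3.3.1]nonane, BrB1C2CCCC1CCC2
Why: Bromoboration: syn addition of B–Br across the terminal alkyne places Br on the internal carbon, and protodeboronation by acetic acid should give the 2-bromo-1-alkene; no stereocentre.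

Step 9
Reactants: 9 (1R,2R)-3,3-dimethyl-2-(3-oxobutyl)cyclobutane-1-carboxylic acid; 13 [(4-bromopent-4-en-1-yl)oxy](tert-butyl)diphenylsilane
Product: 17 4-[(1R,4S)-4-[5-[tert-butyl(diphenyl)silyl]oxypent-1-en-2-yl]-2,2-dimethylcyclobutyl]butan-2-one, via tetrachlorophthalimidyl ester 14 (not isolated), via alkenylmagnesium bromide 15 (not isolated), via alkenylzinc chloride 16 (not isolated)
Conditions: (a) 9, N-hydroxytetrachlorophthalimide, DIC, DMAP (cat.), CH2Cl2, rt; (b) 13, Mg, LiCl, THF, then ZnCl2; (c) Ni(acac)2 (10 mol%), 2,2′-bipyridine (10 mol%), THF/DMF, rt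
Reagents that add atoms: none
Why: Ni-catalysed decarboxylative alkenylation of a redox-active ester (Negishi type): single-electron reduction of 14 releases CO2 and a cyclobutyl radical at C1, and its capture by alkenyl–Ni followed by reductive elimination should occur on the face opposite the C2 side chain, so the trans (1S) configuration is set under control of the untouched (2R) centre whatever the C1 configuration of the acid.

Step 10
Reactants: 17 4-[(1R,4S)-4-[5-[tert-butyl(diphenyl)silyl]oxypent-1-en-2-yl]-2,2-dimethylcyclobutyl]butan-2-one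
Product: 18 4-[(1R,4S)-4-(5-hydroxypent-1-en-2-yl)-2,2-dimethylcyclobutyl]butan-2-one
Conditions: TBAF, THF, 0 °C → rt
Reagents that add atoms: none
Why: Fluoride-induced desilylation should free the primary alcohol without touching the ketone, the alkene or either stereocentre (neither is acidic).

Step 11
Reactants: 18 4-[(1R,4S)-4-(5-hydroxypent-1-en-2-yl)-2,2-dimethylcyclobutyl]butan-2-one; 19 linoleic acid
Product: 20 4-[(1S,2R)-3,3-dimethyl-2-(3-oxobutyl)cyclobutyl]pent-4-en-1-yl (9Z,12Z)-octadeca-9,12-dienoate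
Conditions: DCC, DMAP (cat.), CH2Cl2, 0 °C → rt
Reagents that add atoms: none
Why: Steglich esterification acylates the primary alcohol under neutral conditions, which should leave the skipped (Z,Z)-diene and both ring stereocentres unchanged.

**Compound list**
1 | 5-bromo-2-methylpent-2-ene | CC(C)=CCCBr | starting material
2 | acrolein | C=CC=O | starting material
3 | (4-methylpent-3-en-1-yl)magnesium bromide | CC(C)=CCC[Mg]Br | intermediate (not isolated)
4 | rac-7-methylocta-1,6-dien-3-ol | C=CC(O)CCC=C(C)C | intermediate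
5 | (3S)-7-methylocta-1,6-dien-3-ol | C=C[C@@H](O)CCC=C(C)C | intermediate
6 | (1R,2S,5R)-6,6-dimethylbicyclo[3.2.0]heptan-2-ol | O[C@H]1CC[C@@H]2[C@H]1CC2(C)C | intermediate
7 | (1R,5R)-6,6-dimethylbicyclo[3.2.0]heptan-2-one | O=C1CC[C@@H]2[C@H]1CC2(C)C | intermediate
8 | (1R,5R)-3-acetyl-6,6-dimethylbicyclo[3.2.0]heptan-2-one | O=C1C(C(C)=O)C[C@@H]2[C@H]1CC2(C)C | intermediate
9 | (1R,2R)-3,3-dimethyl-2-(3-oxobutyl)cyclobutane-1-carboxylic acid | OC(=O)[C@@H]1CC(C)(C)[C@@H]1CCC(C)=O | intermediate
10 | pent-4-yn-1-ol | C#CCCCO | starting material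
11 | tert-butyl(pent-4-yn-1-yloxy)diphenylsilane | C#CCCCO[Si](c1ccccc1)(c1ccccc1)C(C)(C)C | intermediate
12 | 9-[(1Z)-2-bromo-5-[tert-butyl(diphenyl)silyl]oxypent-1-en-1-yl]-9-borabicyclo[3.3.1]nonane | Br/C(CCCO[Si](c1ccccc1)(c1ccccc1)C(C)(C)C)=C\B1C2CCCC1CCC2 | intermediate (not isolated)
13 | [(4-bromopent-4-en-1-yl)oxy](tert-butyl)diphenylsilane | C=C(Br)CCCO[Si](c1ccccc1)(c1ccccc1)C(C)(C)C | intermediate
14 | 4,5,6,7-tetrachloro-1,3-dioxoisoindolin-2-yl (1R,2R)-3,3-dimethyl-2-(3-oxobutyl)cyclobutane-1-carboxylate | O=C(ON1C(=O)c2c(Cl)c(Cl)c(Cl)c(Cl)c2C1=O)[C@@H]3CC(C)(C)[C@@H]3CCC(C)=O | intermediate (not isolated)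
15 | [5-[tert-butyl(diphenyl)silyl]oxypent-1-en-2-yl]magnesium bromide | C=C([Mg]Br)CCCO[Si](c1ccccc1)(c1ccccc1)C(C)(C)C | intermediate (not isolated)
16 | [5-[tert-butyl(diphenyl)silyl]oxypent-1-en-2-yl]zinc chloride | C=C([Zn]Cl)CCCO[Si](c1ccccc1)(c1ccccc1)C(C)(C)C | intermediate (not isolated)
17 | 4-[(1R,4S)-4-[5-[tert-butyl(diphenyl)silyl]oxypent-1-en-2-yl]-2,2-dimethylcyclobutyl]butan-2-one | C=C(CCCO[Si](c1ccccc1)(c1ccccc1)C(C)(C)C)[C@H]1CC(C)(C)[C@@H]1CCC(C)=O | intermediate
18 | 4-[(1R,4S)-4-(5-hydroxypent-1-en-2-yl)-2,2-dimethylcyclobutyl]butan-2-one | C=C(CCCO)[C@H]1CC(C)(C)[C@@H]1CCC(C)=O | intermediate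
19 | linoleic acid, (9Z,12Z)-octadeca-9,12-dienoic acid | CCCCC/C=C\C/C=C\CCCCCCCC(=O)O | starting material
20 | 4-[(1S,2R)-3,3-dimethyl-2-(3-oxobutyl)cyclobutyl]pent-4-en-1-yl (9Z,12Z)-octadeca-9,12-dienoate | C=C(CCCOC(=O)CCCCCCC/C=C\C/C=C\CCCCC)[C@H]1CC(C)(C)[C@@H]1CCC(C)=O | target

**Step count and risks**
Total step count: 11. Longest linear sequence: 9 (steps 1–6, 9, 10, 11).

Steps most likely to fail:

Step 3. The photobicyclisation may be slow because the trisubstituted alkene binds Cu(I) weakly, or the endo/exo facial selectivity may be too low, which would erode enantiopurity after step 4. The fallback sets out from 4 and comes back at 6. Oxidation of 4 with Dess–Martin periodinane should give 7-methylocta-1,6-dien-3-one F1. Direct irradiation (about 350 nm, dilute MeCN) should then bring about the intramolecular enone–alkene [2+2] photocycloaddition with 1,5-closure (rule of five) to racemic cis-6,6-dimethylbicyclo[3.2.0]heptan-2-one F2. NaBH4 reduction from the convex face should give racemic endo-6,6-dimethylbicyclo[3.2.0]heptan-2-ol F3. Lipase-catalysed acylation (Candida antarctica lipase B, vinyl acetate) is expected to convert the (2R)-enantiomer into (1S,2R,5S)-6,6-dimethylbicyclo[3.2.0]heptan-2-yl acetate F4 and to leave the (1R,2S,5R)-alcohol, which is 6.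

Step 9. Radical capture may show poor facial selectivity (cis/trans mixture), the organometallic may add to the methyl ketone, or the hindered α-substituted alkenylzinc may couple sluggishly. The fallback sets out from 9 and comes back at 18.
- Amide coupling of 9 (EDC, MeNHOMe·HCl) should give (1R,2R)-N-methoxy-N,3,3-trimethyl-2-(3-oxobutyl)cyclobutane-1-carboxamide F5.
- Ketalisation (ethylene glycol, PPTS) should give (1R,2R)-N-methoxy-N,3,3-trimethyl-2-[2-(2-methyl-1,3-dioxolan-2-yl)ethyl]cyclobutane-1-carboxamide F6.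
- Addition of [3-[tert-butyl(dimethyl)silyl]oxypropyl]magnesium bromide F7 (from the commercial bromide and Mg) should give the cis ketone 4-[tert-butyl(dimethyl)silyl]oxy-1-[(1R,2R)-3,3-dimethyl-2-[2-(2-methyl-1,3-dioxolan-2-yl)ethyl]cyclobutyl]butan-1-one F8.
- Equilibration with NaOMe/MeOH should epimerise C1 to the more stable trans ketone 4-[tert-butyl(dimethyl)silyl]oxy-1-[(1S,2R)-3,3-dimethyl-2-[2-(2-methyl-1,3-dioxolan-2-yl)ethyl]cyclobutyl]butan-1-one F9; Claisen-type re-closure is excluded because the second ketone is masked.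
- Wittig methylenation (Ph3P=CH2) should give tert-butyl-[4-[(1S,2R)-3,3-dimethyl-2-[2-(2-methyl-1,3-dioxolan-2-yl)ethyl]cyclobutyl]pent-4-enoxy]dimethylsilane F10.
- Dilute aqueous HCl in THF should remove the dioxolane and the silyl group to give 18.

Step 6. Hydroxide may attack the acetyl carbonyl, so that the diketone is deacetylated back to the bicyclic ketone instead of being ring-opened. The fallback sets out from 7 and comes back at 9. Silylation (TMSOTf, Et3N) should give (1R,5R)-6,6-dimethyl-2-(trimethylsilyloxy)bicyclo[3.2.0]hept-2-ene F11. Ozonolysis (O3, CH2Cl2/MeOH, −78 °C; Me2S) should cleave the C2=C3 bond to (1R,2R)-3,3-dimethyl-2-(2-oxoethyl)cyclobutane-1-carboxylic acid F12. Wittig reaction with excess ylide from (1-methoxyethyl)triphenylphosphonium chloride/KHMDS should give (1R,2R)-2-(3-methoxybut-2-en-1-yl)-3,3-dimethylcyclobutane-1-carboxylic acid F13. Mild aqueous acid should hydrolyse the enol ether to the methyl ketone 9.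

**Further compounds**
F1 | step 3 | 7-methylocta-1,6-dien-3-one | C=CC(=O)CCC=C(C)C
F2 | step 3 | rac-cis-6,6-dimethylbicyclo[3.2.0]heptan-2-one | O=C1CC[C@@H]2[C@H]1CC2(C)C.O=C1CC[C@H]2[C@@H]1CC2(C)C
F3 | step 3 | rac-endo-6,6-dimethylbicyclo[3.2.0]heptan-2-ol | O[C@H]1CC[C@@H]2[C@H]1CC2(C)C.O[C@@H]1CC[C@H]2[C@@H]1CC2(C)C
F4 | step 3 | (1S,2R,5S)-6,6-dimethylbicyclo[3.2.0]heptan-2-yl acetate | CC(=O)O[C@@H]1CC[C@H]2[C@@H]1CC2(C)C
F5 | step 9 | (1R,2R)-N-methoxy-N,3,3-trimethyl-2-(3-oxobutyl)cyclobutane-1-carboxamide | CON(C)C(=O)[C@@H]1CC(C)(C)[C@@H]1CCC(C)=O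
F6 | step 9 | (1R,2R)-N-methoxy-N,3,3-trimethyl-2-[2-(2-methyl-1,3-dioxolan-2-yl)ethyl]cyclobutane-1-carboxamide | CON(C)C(=O)[C@@H]1CC(C)(C)[C@@H]1CCC2(C)OCCO2
F7 | step 9 | [3-[tert-butyl(dimethyl)silyl]oxypropyl]magnesium bromide | CC(C)(C)[Si](C)(C)OCCC[Mg]Br
F8 | step 9 | 4-[tert-butyl(dimethyl)silyl]oxy-1-[(1R,2R)-3,3-dimethyl-2-[2-(2-methyl-1,3-dioxolan-2-yl)ethyl]cyclobutyl]butan-1-one | CC(C)(C)[Si](C)(C)OCCCC(=O)[C@@H]1CC(C)(C)[C@@H]1CCC2(C)OCCO2
F9 | step 9 | 4-[tert-butyl(dimethyl)silyl]oxy-1-[(1S,2R)-3,3-dimethyl-2-[2-(2-methyl-1,3-dioxolan-2-yl)ethyl]cyclobutyl]butan-1-one | CC(C)(C)[Si](C)(C)OCCCC(=O)[C@H]1CC(C)(C)[C@@H]1CCC2(C)OCCO2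
F10 | step 9 | tert-butyl-[4-[(1S,2R)-3,3-dimethyl-2-[2-(2-methyl-1,3-dioxolan-2-yl)ethyl]cyclobutyl]pent-4-enoxy]dimethylsilane | C=C(CCCO[Si](C)(C)C(C)(C)C)[C@H]1CC(C)(C)[C@@H]1CCC2(C)OCCO2
F11 | step 6 | (1R,5R)-6,6-dimethyl-2-(trimethylsilyloxy)bicyclo[3.2.0]hept-2-ene | C[Si](C)(C)OC1=CC[C@@H]2[C@H]1CC2(C)C
F12 | step 6 | (1R,2R)-3,3-dimethyl-2-(2-oxoethyl)cyclobutane-1-carboxylic acid | OC(=O)[C@@H]1CC(C)(C)[C@@H]1CC=O
F13 | step 6 | (1R,2R)-2-(3-methoxybut-2-en-1-yl)-3,3-dimethylcyclobutane-1-carboxylic acid | OC(=O)[C@@H]1CC(C)(C)[C@@H]1CC=C(C)OC
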